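**Remarks on the chemistry.** Flavonoid numbering is used: O1, C2, C3, C4 (C=O), C4a, C5–C8, C8a for rings C and A; C1'–C6' for ring B; C1'' for the prenyl CH2. At C2 the CIP order is O1 > C1' > C3 > H, so the given SMILES is the (2S) enantiomer. MOM = methoxymethyl. 5,7-Dihydroxy-4H-chromen-4-one (1), prenyl bromide (3) and 4-bromo-2-methoxyphenol (9) are taken as purchased.

**Compound numbers:** 1 5,7-dihydroxychromone; 2 its 7-MOM ether; 3 prenyl bromide; 4 the 5-O-prenyl ether of 2; 5 and 6 the two dienones of the rearrangement (not isolated); 7 5-hydroxy-7-MOM-8-prenylchromone; 8 5,7-bis-MOM-8-prenylchromone; 9 4-bromo-2-methoxyphenol; 10 its MOM ether; 11 the aryllithium and 12 the borate from 10 (not isolated); 13 the arylboronic acid; 14 the tris-MOM flavanone; 15 the target.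

## The problem

The target is a (2S)-flavanone: ring A and ring C form a 2,3-dihydro-4H-chromen-4-one, ring B (4-hydroxy-3-methoxyphenyl) sits on C2, free phenols sit on C5, C7 and C4', and a prenyl group sits on C8. The only stereocentre, C2, is a benzylic ether carbon β to the C4 ketone. O1 can leave from it by E1cB ring opening to a 2'-hydroxychalcone, so C2 racemizes under base, and more slowly under hot acid or Lewis acid. These are the conditions of the classical chalcone closure, and no second stereocentre is available to control C2. Ring A is a phloroglucinol in which C6 and C8 are almost equally nucleophilic. They differ only in which flanking oxygen is O1, so direct C-prenylation or an unbiased chalcone closure gives 6-/8-prenyl mixtures. The prenyl alkene next to the C7 hydroxyl adds that hydroxyl under strong acid (dimethylchroman formation) and does not survive hydrogenolysis, and three free phenols rule out strongly basic late steps.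

The feature that opens another entry is that C2 is the β-carbon of the vinylogous ester O1–C2–C3–C4(=O) in ring C and carries ring B through the single bond C2–C1'. The C2=C3 dehydro compound (a chromone) is therefore a flat, achiral Michael acceptor, and ring B can be added to it as a nucleophile, forming the last skeletal bond and the stereocentre together. A second feature settles the regiochemistry: C8 lies para to the C5 oxygen, and O5 can never be confused with O1, so a prenyl group placed on O5 can be relayed through C6 to C8 by two [3,3] shifts.

## Retrosynthesis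

**15 ⇐ 14.** The three O–CH2OCH3 bonds at O5, O7 and O4' are cut. MOM is chosen because it survives base, hydride, organolithium and the Lewis acid used earlier, and comes off by acetal exchange without base, so C2 never sees the conditions that open ring C. The forward step must cleave three aryl acetals without hydrating or cyclizing the prenyl group.

**14 ⇐ 8 + 13.** The C2–C1' bond is cut. The neighbouring cuts at C2 are O1–C2 (chalcone closure, reversible and racemizing) and C2–H (reduction of a flavone, which needs a longer precursor and has to spare the prenyl alkene). The C2–C1' cut is the only one that leaves ring C closed, gives two precursors of comparable size (the achiral chromone 8 and the arylboronic acid 13), and forms the stereocentre in an irreversible C–C bond formation under catalyst control. It also places the creation of the labile stereocentre in the second-to-last step. The forward reaction has to deliver the aryl group to the Re face of C2 and protonate the metal enolate before O1 can be eliminated.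

**8 ⇐ 7 ⇐ 4 (through 5 and 6).** The O5–MOM bond is cut first, then the C8–C1'' bond is traced back to an O5–C1'' bond. Direct C-prenylation of a 5,7-dioxygenated chromone would not distinguish C6 from C8, and a cross-coupling would need a regioselective halogenation. In the ether 4 the prenyl group sits on the one oxygen that is certain not to be O1. The aromatic Claisen shift can only reach C6, since C4a is blocked, and the following Cope shift can only reach C8. The relay is run on the achiral chromone, so no stereocentre is exposed to hot Lewis acid, which would be the case if the rearrangement followed the arylation. The forward reaction must let the Cope shift of dienone 5 outrun its enolization.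

**4 ⇐ 2 + 3; 2 ⇐ 1.** The O5–C1'' bond and the O7–MOM bond are cut. The two hydroxyls of 1 differ strongly: O7–H is the acidic, unhindered vinylogous acid, and O5–H is chelated to C4=O. One equivalent of MOMCl should therefore go to O7, and the remaining chelated phenol is then alkylated by prenyl bromide 3.

**13 ⇐ 10 ⇐ 9.** The C–B bond and the O–MOM bond are cut. Bromine in 9 already sits para to the hydroxyl and meta to the methoxy group, which is the substitution pattern of ring B. Protection, bromine–lithium exchange (through 11) and borylation (through 12) give 13 in two steps.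

## Roads not taken

**Alternative 1:** the most obvious route cuts O1–C2. Forward: Claisen–Schmidt condensation of 1-[2-hydroxy-4,6-bis(methoxymethoxy)-3-(3-methylbut-2-en-1-yl)phenyl]ethanone A1 with the protected vanillin gives the 2'-hydroxychalcone A2, and intramolecular oxa-Michael addition closes ring C. The chosen plan is better because this closure is reversible and goes through the same enolate that racemizes the product, so enantiocontrol has to work against an equilibrium. The 6'-alkoxy group also twists the enone of A2 out of conjugation, which slows the closure and weakens any catalyst control. A1 needs its own prenyl-placing sequence with O2'–H distinguished from O6'–H, so no steps are saved.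

**Alternative 2:** cut O1–C2 with inversion instead. Forward: Mitsunobu cyclization of the (3R)-β-hydroxy ketone A3, in which O2'–H displaces the activated benzylic hydroxyl. The chosen plan is better because the carbinol carbon of A3 is benzylic and para to an alkoxy group. The activated intermediate can therefore ionize (loss of configuration) or eliminate to the chalcone A2. A3 also needs an enantioselective aldol or reduction of its own and carries the stereocentre through more steps.

**Alternative 3:** cut the C2–H bond. Forward: enantioselective conjugate reduction (copper hydride) or hydrogenation of the 8-prenylflavone A4. The chosen plan is better because A4 costs about three more steps from A1 (acylation, Baker–Venkataraman shift, cyclodehydration). Its β-carbon bears both an aryl group and O1 and is a sluggish acceptor. Hydrogenation catalysts would also attack the prenyl alkene or the C4 ketone, and the catalyst would have to tell an aryl group from an oxygen substituent at C2.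

Key step: step 7

## Route

**Step 1**
Reactants: 1 5,7-dihydroxy-4H-chromen-4-one
Product: 2 5-hydroxy-7-(methoxymethoxy)-4H-chromen-4-one
Conditions: MOMCl (1.1 equiv), K2CO3, acetone, 0 °C to rt
Reagents that add atoms: chloromethyl methyl ether, COCCl
Why: Williamson-type acetal ether formation; O7–H is the acidic, unhindered vinylogous acid while O5–H is tied up in the hydrogen bond to C4=O, so one equivalent of MOMCl should go to O7.

**Step 2**
Reactants: 2 5-hydroxy-7-(methoxymethoxy)-4H-chromen-4-one; 3 1-bromo-3-methylbut-2-ene (prenyl bromide)
Product: 4 7-(methoxymethoxy)-5-[(3-methylbut-2-en-1-yl)oxy]-4H-chromen-4-one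
Conditions: 3 (1.3 equiv), K2CO3, DMF, 50 °C
Reagents that add atoms: none
Why: Williamson ether synthesis on the only remaining acidic site; in a dipolar aprotic solvent the chelated phenoxide should be alkylated on oxygen by the primary allylic bromide (SN2), and the chromone has no base-labile stereocentre.

**Step 3**
Reactants: 4 7-(methoxymethoxy)-5-[(3-methylbut-2-en-1-yl)oxy]-4H-chromen-4-one
Product: 7 5-hydroxy-7-(methoxymethoxy)-8-(3-methylbut-2-en-1-yl)-4H-chromen-4-one, via ortho-dienone 5 (not isolated), via para-dienone 6 (not isolated)
Conditions: Eu(fod)3 (10 mol %; fod = 6,6,7,7,8,8,8-heptafluoro-2,2-dimethyloctane-3,5-dionate), NaHCO3, PhCl, 85 °C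
Reagents that add atoms: none
Why: Lewis-acid-accelerated aromatic Claisen–Cope (para-Claisen) rearrangement: trivalent europium chelated between C4=O and O5 speeds the [3,3] shift to C6 (the only open ortho position), giving 5 with a 2-methylbut-3-en-2-yl group, and a second [3,3] (Cope) shift carries it to C8 as a normal prenyl group (6), which tautomerizes to the chelated phenol 7. The crowded C6 between C5=O and the C7 ether and the acid-scavenging NaHCO3 should favour the Cope shift over enolization of 5.

**Step 4**
Reactants: 7 5-hydroxy-7-(methoxymethoxy)-8-(3-methylbut-2-en-1-yl)-4H-chromen-4-one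
Product: 8 5,7-bis(methoxymethoxy)-8-(3-methylbut-2-en-1-yl)-4H-chromen-4-one
Conditions: NaH, DMF, 0 °C; MOMCl (1.3 equiv), 0 °C to rt
Reagents that add atoms: chloromethyl methyl ether, COCCl
Why: Williamson-type MOM protection after irreversible deprotonation, needed because O5–H is chelated; it removes the last acidic proton, which under the basic key step would give an unreactive phenoxide.

**Step 5**
Reactants: 9 4-bromo-2-methoxyphenol
Product: 10 4-bromo-2-methoxy-1-(methoxymethoxy)benzene
Conditions: MOMCl (1.2 equiv), K2CO3, acetone, rt
Reagents that add atoms: chloromethyl methyl ether, COCCl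
Why: Williamson-type MOM protection of a simple phenol; the group matches those on 8 so that one final operation frees all three phenols.

**Step 6**
Reactants: 10 4-bromo-2-methoxy-1-(methoxymethoxy)benzene
Product: 13 [3-methoxy-4-(methoxymethoxy)phenyl]boronic acid, via aryllithium 11 (not isolated), via lithium triisopropoxyborate 12 (not isolated)
Conditions: n-BuLi, THF, −78 °C; B(OiPr)3, −78 °C to rt; aq. HCl to pH 5–6, 0 °C
Reagents that add atoms: triisopropyl borate, CC(C)OB(OC(C)C)OC(C)C; water, O
Why: Bromine–lithium exchange at −78 °C is much faster than ortho-lithiation next to the MOM ether; the aryllithium is trapped by the borate and the ate complex is hydrolysed at a pH that leaves the aryl MOM ether intact.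

**Step 7**
Reactants: 8 5,7-bis(methoxymethoxy)-8-(3-methylbut-2-en-1-yl)-4H-chromen-4-one; 13 [3-methoxy-4-(methoxymethoxy)phenyl]boronic acid
Product: 14 (2S)-5,7-bis(methoxymethoxy)-2-[3-methoxy-4-(methoxymethoxy)phenyl]-8-(3-methylbut-2-en-1-yl)-2,3-dihydro-4H-chromen-4-one
Conditions: [RhCl(C2H4)2]2 (2.5 mol %), (S,S)-Ph-bod* [(1S,4S)-2,5-diphenylbicyclo[2.2.2]octa-2,5-diene] (5.5 mol %), 13 (2.5 equiv), KOH (20 mol %), toluene/H2O (10:1), 30 °C
Reagents that add atoms: none
Why: Hayashi–Miyaura-type asymmetric 1,4-addition: the hydroxorhodium–diene complex (monovalent rhodium) takes the aryl group from 13, the chromone C2=C3 bond inserts into the Rh–aryl bond, and water protonates the resulting oxa-π-allyl rhodium enolate at C3, releasing 14 and the Rh–OH species. The closest known reaction type is the rhodium/chiral diene-catalysed addition of arylboronic acids to chromones, which gives 2-arylchroman-4-ones. No ring is closed; the step forms the C2–C1' bond that joins ring B to the finished ring A/ring C core, so the precursors 8 (flat, achiral) and 13 are far simpler than 14. The only new stereocentre, C2, is controlled by the C2-symmetric diene: aryl delivery to the Re face of C2 (the face on which O1, C3, H run clockwise) gives 2S; the stereochemical model for cyclic enones points to the (S,S)-diene, and the mirror-image ligand is to be used should the first run show the opposite sense. The step needs 1,4- over 1,2-addition (inherent to aryl–rhodium insertion into an enone), protonation of the rhodium enolate faster than β-elimination of O1 (ring opening to a chalcone would cost enantiopurity), and no reaction at the prenyl alkene. The water-rich medium at 30 °C and the low base loading should secure the protonation, the unactivated trisubstituted alkene should not insert, and the MOM ethers at O5 and O7 keep the chromone from becoming an unreactive phenoxide.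

**Step 8**
Reactants: 14 (2S)-5,7-bis(methoxymethoxy)-2-[3-methoxy-4-(methoxymethoxy)phenyl]-8-(3-methylbut-2-en-1-yl)-2,3-dihydro-4H-chromen-4-one
Product: 15 (2S)-5,7-dihydroxy-2-(4-hydroxy-3-methoxyphenyl)-8-(3-methylbut-2-en-1-yl)-2,3-dihydro-4H-chromen-4-one
Conditions: 3 M aq. HCl/MeOH (1:4), 45 °C, stopped as soon as the third MOM group is gone
Reagents that add atoms: none
Why: Acid-catalysed acetal exchange moves the three CH2OCH3 units to methanol; no base is present, so the E1cB opening of ring C is not available, and the freed O5–H hydrogen bond to C4=O further stabilizes the closed flavanone. Brief, dilute acid at this temperature should leave the trisubstituted prenyl alkene untouched.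

## Compound list

1 | 5,7-dihydroxy-4H-chromen-4-one | O=c1ccoc2cc(O)cc(O)c12 | starting material
2 | 5-hydroxy-7-(methoxymethoxy)-4H-chromen-4-one | O=c1ccoc2cc(OCOC)cc(O)c12 | intermediate
3 | 1-bromo-3-methylbut-2-ene (prenyl bromide) | CC(C)=CCBr | starting material
4 | 7-(methoxymethoxy)-5-[(3-methylbut-2-en-1-yl)oxy]-4H-chromen-4-one | O=c1ccoc2cc(OCOC)cc(OCC=C(C)C)c12 | intermediate
5 | 7-(methoxymethoxy)-6-(2-methylbut-3-en-2-yl)-6H-chromene-4,5-dione (ortho-dienone, racemic at C6, not isolated) | O=C1C=COC2=C1C(=O)C(C(C)(C)C=C)C(OCOC)=C2 | intermediate
6 | 7-(methoxymethoxy)-8-(3-methylbut-2-en-1-yl)-8H-chromene-4,5-dione (para-dienone, racemic at C8, not isolated) | O=C1C=COC2=C1C(=O)C=C(OCOC)C2CC=C(C)C | intermediate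
7 | 5-hydroxy-7-(methoxymethoxy)-8-(3-methylbut-2-en-1-yl)-4H-chromen-4-one | O=c1ccoc2c(CC=C(C)C)c(OCOC)cc(O)c12 | intermediate
8 | 5,7-bis(methoxymethoxy)-8-(3-methylbut-2-en-1-yl)-4H-chromen-4-one | O=c1ccoc2c(CC=C(C)C)c(OCOC)cc(OCOC)c12 | intermediate
9 | 4-bromo-2-methoxyphenol | COc1cc(Br)ccc1O | starting material
10 | 4-bromo-2-methoxy-1-(methoxymethoxy)benzene | COCOc1ccc(Br)cc1OC | intermediate
11 | [3-methoxy-4-(methoxymethoxy)phenyl]lithium (not isolated) | [Li]c1ccc(OCOC)c(OC)c1 | intermediate
12 | lithium [3-methoxy-4-(methoxymethoxy)phenyl]tri(propan-2-yloxy)borate (not isolated) | [Li+].CC(C)O[B-](OC(C)C)(OC(C)C)c1ccc(OCOC)c(OC)c1 | intermediate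
13 | [3-methoxy-4-(methoxymethoxy)phenyl]boronic acid | COCOc1ccc(B(O)O)cc1OC | intermediate
14 | (2S)-5,7-bis(methoxymethoxy)-2-[3-methoxy-4-(methoxymethoxy)phenyl]-8-(3-methylbut-2-en-1-yl)-2,3-dihydro-4H-chromen-4-one | COc1cc([C@@H]2CC(=O)c3c(OCOC)cc(OCOC)c(CC=C(C)C)c3O2)ccc1OCOC | intermediate
15 | (2S)-5,7-dihydroxy-2-(4-hydroxy-3-methoxyphenyl)-8-(3-methylbut-2-en-1-yl)-2,3-dihydro-4H-chromen-4-one | COc1cc([C@@H]2CC(=O)c3c(O)cc(O)c(CC=C(C)C)c3O2)ccc1O | target

## Step count and risks

Total steps: 8. Longest linear sequence: 6 (steps 1, 2, 3, 4, 7, 8); steps 5 and 6 form the two-step branch to 13.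

**Step 7 (key step).** Three things may go wrong. Insertion into the electron-rich, doubly alkoxylated chromone may be slow, so that protodeboronation of the electron-rich boronic acid consumes 13. β-Elimination of O1 from the rhodium enolate, or base-induced retro-oxa-Michael opening of the product, may erode the enantiopurity. The ligand antipode may give the opposite sense, which is cured by the mirror-image diene. The fallback does not rely on the C2–C1' bond formation and sets out from 8. Aqueous KOH in ethanol at reflux opens the chromone with loss of C2 as formate and gives 1-[2-hydroxy-4,6-bis(methoxymethoxy)-3-(3-methylbut-2-en-1-yl)phenyl]ethanone F1 (the compound labelled A1 above). Aryllithium 11, generated from 10 as in step 6, is quenched with DMF to give 3-methoxy-4-(methoxymethoxy)benzaldehyde F2. Claisen–Schmidt condensation of F1 and F2 (KOH, EtOH/H2O, rt) gives the (E)-chalcone F3 (the compound labelled A2 above). NaOAc in refluxing ethanol closes it to the racemic flavanone F4. Kinetic resolution of F4 by asymmetric transfer hydrogenation (RuCl(p-cymene)[(R,R)-TsDPEN], HCO2H/Et3N, EtOAc, rt; the catalyst antipode that consumes the (2R)-ketone, as the usual aryl ketone model suggests) reduces the unwanted enantiomer to the (2R,4R)-cis-flavan-4-ol F5 and leaves (2S)-ketone 14, which is separated by chromatography. The route is rejoined at 14, at the cost of half the material.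

**Step 3.** Enolization of dienone 5 before the Cope shift would leave the 2-methylbut-3-en-2-yl group at C6. Ionization of the allyl ether under the Lewis acid would return 2. The fallback places the C8 substituent by cross-coupling and sets out from 1. Double protection (NaH, MOMCl, DMF) gives 5,7-bis(methoxymethoxy)-4H-chromen-4-one F6. Electrophilic iodination (N-iodosuccinimide, DMF, rt), which for 5,7-dialkoxychromones is directed to C8, gives 8-iodo-5,7-bis(methoxymethoxy)-4H-chromen-4-one F7. Stille coupling with tributyl(3-methylbut-2-en-1-yl)stannane (Pd(PPh3)4, DMF, 90 °C) joins the prenyl group through its CH2 terminus. The route is rejoined at 8, bypassing compounds 2 to 7.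

**Step 8.** Prolonged acid may add O7–H across the prenyl alkene (chroman formation), or open and reclose ring C with loss of enantiopurity. The fallback avoids protic acid and sets out from 14. TMSOTf and 2,2'-bipyridyl in CH2Cl2 at 0 °C exchange each aryl MOM ether for a trimethylsilyl ether, giving the tris(trimethylsilyl) ether F8. Aqueous methanol at rt then hydrolyses the silyl ethers, and the route is rejoined at 15.

**Step 6.** Competing lithiation ortho to the MOM ether, loss of the MOM group on acidification, or protodeboronation and boroxine formation during isolation may lower the supply of 13. The fallback replaces the organolithium by a catalytic borylation and sets out from 10. Miyaura borylation (bis(pinacolato)diboron, PdCl2(dppf), KOAc, dioxane, 85 °C) gives the pinacol boronate 2-[3-methoxy-4-(methoxymethoxy)phenyl]-4,4,5,5-tetramethyl-1,3,2-dioxaborolane F9. Oxidative removal of pinacol (NaIO4, NH4OAc, acetone/H2O, rt) gives the boronic acid, and the route is rejoined at 13.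

**Step 2.** The chelated phenoxide may react slowly, or be alkylated on carbon (C6 or C8) instead of on oxygen. The fallback activates the alcohol instead of the phenoxide and sets out from 2. Mitsunobu etherification with 3-methylbut-2-en-1-ol (PPh3, diisopropyl azodicarboxylate, THF, 0 °C to rt) uses the phenol only as the acid component, and the route is rejoined at 4. No new compound is made.

## Further compounds

F1 | step 7 | 1-[2-hydroxy-4,6-bis(methoxymethoxy)-3-(3-methylbut-2-en-1-yl)phenyl]ethanone | CC(=O)c1c(O)c(CC=C(C)C)c(OCOC)cc1OCOC
F2 | step 7 | 3-methoxy-4-(methoxymethoxy)benzaldehyde | COCOc1ccc(C=O)cc1OC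
F3 | step 7 | (E)-1-[2-hydroxy-4,6-bis(methoxymethoxy)-3-(3-methylbut-2-en-1-yl)phenyl]-3-[3-methoxy-4-(methoxymethoxy)phenyl]prop-2-en-1-one | COCOc1ccc(/C=C/C(=O)c2c(O)c(CC=C(C)C)c(OCOC)cc2OCOC)cc1OC
F4 | step 7 | racemic 5,7-bis(methoxymethoxy)-2-[3-methoxy-4-(methoxymethoxy)phenyl]-8-(3-methylbut-2-en-1-yl)-2,3-dihydro-4H-chromen-4-one | COc1cc(C2CC(=O)c3c(OCOC)cc(OCOC)c(CC=C(C)C)c3O2)ccc1OCOC
F5 | step 7 | (2R,4R)-5,7-bis(methoxymethoxy)-2-[3-methoxy-4-(methoxymethoxy)phenyl]-8-(3-methylbut-2-en-1-yl)-3,4-dihydro-2H-chromen-4-ol | COc1cc([C@H]2C[C@@H](O)c3c(OCOC)cc(OCOC)c(CC=C(C)C)c3O2)ccc1OCOC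
F6 | step 3 | 5,7-bis(methoxymethoxy)-4H-chromen-4-one | O=c1ccoc2cc(OCOC)cc(OCOC)c12
F7 | step 3 | 8-iodo-5,7-bis(methoxymethoxy)-4H-chromen-4-one | O=c1ccoc2c(I)c(OCOC)cc(OCOC)c12
F8 | step 8 | (2S)-2-[3-methoxy-4-(trimethylsilyloxy)phenyl]-8-(3-methylbut-2-en-1-yl)-5,7-bis(trimethylsilyloxy)-2,3-dihydro-4H-chromen-4-one | COc1cc([C@@H]2CC(=O)c3c(O[Si](C)(C)C)cc(O[Si](C)(C)C)c(CC=C(C)C)c3O2)ccc1O[Si](C)(C)C
F9 | step 6 | 2-[3-methoxy-4-(methoxymethoxy)phenyl]-4,4,5,5-tetramethyl-1,3,2-dioxaborolane | COCOc1ccc(B2OC(C)(C)C(C)(C)O2)cc1OC
F0 | step 2 | none | none
A1 | alternative 1 | 1-[2-hydroxy-4,6-bis(methoxymethoxy)-3-(3-methylbut-2-en-1-yl)phenyl]ethanone | CC(=O)c1c(O)c(CC=C(C)C)c(OCOC)cc1OCOC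
A2 | alternative 1 | (E)-1-[2-hydroxy-4,6-bis(methoxymethoxy)-3-(3-methylbut-2-en-1-yl)phenyl]-3-[3-methoxy-4-(methoxymethoxy)phenyl]prop-2-en-1-one | COCOc1ccc(/C=C/C(=O)c2c(O)c(CC=C(C)C)c(OCOC)cc2OCOC)cc1OC
A3 | alternative 2 | (3R)-3-hydroxy-1-[2-hydroxy-4,6-bis(methoxymethoxy)-3-(3-methylbut-2-en-1-yl)phenyl]-3-[3-methoxy-4-(methoxymethoxy)phenyl]propan-1-one | COCOc1ccc([C@H](O)CC(=O)c2c(O)c(CC=C(C)C)c(OCOC)cc2OCOC)cc1OC
A4 | alternative 3 | 5,7-bis(methoxymethoxy)-2-[3-methoxy-4-(methoxymethoxy)phenyl]-8-(3-methylbut-2-en-1-yl)-4H-chromen-4-one | COc1cc(-c2cc(=O)c3c(OCOC)cc(OCOC)c(CC=C(C)C)c3o2)ccc1OCOC
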